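**Plan**
- The C4 formyl group is unmasked last from a dimethyl acetal. The indenone is then cut at C3–C3a and C1–C2, which gives 2-bromo-3-(dimethoxymethyl)-6-methylbenzaldehyde and 3-(prop-1-ynyl)guaiazulene.
- Enabling feature: the enone C1(=O)–C2(guaiazulen-3-yl)=C3(CH3) is fused to the benzene ring through C3a and C7a (CHO at C4, CH3 at C7). C2 and C3 are therefore the carbons of an internal alkyne, C3a is the former C–Br carbon and C1 the former formyl carbon on C7a.
- The alkyne is cut at the azulene C3–C(sp) bond (iodination, Sonogashira coupling with propyne). The bromoaldehyde is cut at its formyl C–aryl bond (iodine–magnesium exchange, DMF) and at its C–Br bond (lithiation between iodine and acetal).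
- Forward: the benzene and azulene rings are bought and the two fragments are made in 3 and 2 steps. The only ring formed, the five-membered indenone ring, closes in the annulation, and acetal hydrolysis finishes the route.
- Stereochemistry: the target has no stereocentre; only regiochemistry (site of lithiation, sense of alkyne insertion) has to be controlled.

Key step: step 6

Assumptions: 3-iodo-4-methylbenzaldehyde, guaiazulene and propyne (as a THF solution) are taken as purchasable. "Guaiazulen-3-yl" means 7-isopropyl-1,4-dimethylazulene bonded through its free five-ring carbon next to C3a, the carbon peri to the C4 methyl.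

**Route**

Step 1
Reactants: 1 3-iodo-4-methylbenzaldehyde
Product: 2 4-(dimethoxymethyl)-2-iodo-1-methylbenzene
Conditions: HC(OMe)3, p-TsOH·H2O (cat.), MeOH, rt; Et3N (trace) before concentration
Reagents that add atoms: trimethyl orthoformate, COC(OC)OC
Why: Acid-catalysed acetalisation of an aromatic aldehyde, driven by the orthoformate as water scavenger, should be clean because the aryl iodide and the methyl group are inert to these conditions.

Step 2
Reactants: 2 4-(dimethoxymethyl)-2-iodo-1-methylbenzene
Product: 4 2-bromo-1-(dimethoxymethyl)-3-iodo-4-methylbenzene, via aryllithium 3 (not isolated)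
Conditions: lithium 2,2,6,6-tetramethylpiperidide (from 2,2,6,6-tetramethylpiperidine and n-BuLi), THF, −78 °C; then BrCCl2CCl2Br, −78 °C
Reagents that add atoms: 1,2-dibromo-1,1,2,2-tetrachloroethane, ClC(Cl)(Br)C(Cl)(Cl)Br
Why: Directed ortho-lithiation should occur at the ring proton between iodine and the acetal carbon, the most acidic one (inductive effect of iodine plus lithium coordination by the acetal oxygens), the hindered amide base does not exchange the iodine, and the aryllithium is brominated by bromine transfer from the perhalogenated ethane.

Step 3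
Reactants: 4 2-bromo-1-(dimethoxymethyl)-3-iodo-4-methylbenzene
Product: 7 2-bromo-3-(dimethoxymethyl)-6-methylbenzaldehyde, via arylmagnesium chloride 5 (not isolated), via hemiaminal magnesium alkoxide 6 (not isolated)
Conditions: iPrMgCl·LiCl, THF, −40 °C; DMF, −40 to 0 °C; aq NH4Cl
Reagents that add atoms: N,N-dimethylformamide, CN(C)C=O
Why: Iodine–magnesium exchange with iPrMgCl·LiCl is far faster at C–I than at C–Br, the ortho-bromoarylmagnesium species should not eliminate to an aryne at this temperature, and Bouveault-type formylation with DMF followed by a buffered quench releases the aldehyde without touching the acetal.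

Step 4
Reactants: 8 guaiazulene (7-isopropyl-1,4-dimethylazulene)
Product: 9 3-iodoguaiazulene (3-iodo-7-isopropyl-1,4-dimethylazulene)
Conditions: N-iodosuccinimide (1.0 equiv), CH2Cl2, 0 °C, dark; short basic alumina plug, used at once
Reagents that add atoms: N-iodosuccinimide, O=C1CCC(=O)N1I
Why: Electrophilic aromatic iodination should take place at C3, the only unsubstituted electron-rich position of the five-membered ring, since C1 is blocked by methyl.

Step 5
Reactants: 9 3-iodoguaiazulene; 10 propyne
Product: 11 3-(prop-1-yn-1-yl)guaiazulene (7-isopropyl-1,4-dimethyl-3-(prop-1-yn-1-yl)azulene)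
Conditions: propyne (THF solution, excess), PdCl2(PPh3)2 (cat.), CuI (cat.), Et3N, THF, rt, sealed vessel
Reagents that add atoms: none
Why: Sonogashira coupling of an aryl iodide with a terminal alkyne runs at room temperature, which suits the sensitive iodoazulene, and it brings in the complete propynyl group so that no strong base is needed on the azulene.

Step 6
Reactants: 7 2-bromo-3-(dimethoxymethyl)-6-methylbenzaldehyde; 11 3-(prop-1-yn-1-yl)guaiazulene
Product: 12 4-(dimethoxymethyl)-2-(guaiazulen-3-yl)-3,7-dimethyl-1H-inden-1-one
Conditions: Pd(OAc)2 (5 mol %), NaOAc, n-Bu4NCl, DMA, 100 °C, argon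
Reagents that add atoms: none
Why: Larock indenone annulation: zerovalent palladium formed from Pd(OAc)2 inserts into the C–Br bond of 7, and the arylpalladium bromide adds syn across the alkyne of 11, the aryl carbon going to the methyl-bearing alkyne carbon (new C3–C3a bond) and palladium to the azulenyl-bearing carbon. The alkenylpalladium carbon then attacks the neighbouring formyl carbon (new C1–C2 bond), closing the five-membered ring by 5-exo-trig addition to C=O, and β-hydride elimination from the palladium alkoxide of the indenol gives the ketone while acetate returns the catalyst to the zerovalent state. The closest known reaction type is the palladium-catalysed annulation of ortho-halobenzaldehydes with aryl-substituted internal alkynes to 2,3-disubstituted indenones. No stereocentre is formed. The step needs regioselective insertion, which the size difference between the guaiazulenyl group (with its peri methyl) and methyl should secure by placing the larger group on the palladium-bearing carbon and hence at C2; it also needs discrimination between the two formyl-level carbons, which the acetal at the future C4 secures.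

Step 7
Reactants: 12 4-(dimethoxymethyl)-2-(guaiazulen-3-yl)-3,7-dimethyl-1H-inden-1-one
Product: 13 2-(guaiazulen-3-yl)-3,7-dimethyl-1-oxo-1H-indene-4-carbaldehyde
Conditions: 1 M aq HCl, THF, rt
Reagents that add atoms: water, O
Why: Acid-catalysed hydrolysis of a dimethyl acetal is fast in dilute aqueous acid at room temperature, conditions that the indenone and the azulene (made less basic by the enone at C3) should survive.

**Compound list**
1 | 3-iodo-4-methylbenzaldehyde | Cc1ccc(C=O)cc1I | starting material
2 | 4-(dimethoxymethyl)-2-iodo-1-methylbenzene | COC(OC)c1ccc(C)c(I)c1 | intermediate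
3 | [2-(dimethoxymethyl)-6-iodo-5-methylphenyl]lithium | COC(OC)c1ccc(C)c(I)c1[Li] | intermediate
4 | 2-bromo-1-(dimethoxymethyl)-3-iodo-4-methylbenzene | COC(OC)c1ccc(C)c(I)c1Br | intermediate
5 | [2-bromo-3-(dimethoxymethyl)-6-methylphenyl]magnesium chloride | COC(OC)c1ccc(C)c([Mg]Cl)c1Br | intermediate
6 | chloromagnesium [2-bromo-3-(dimethoxymethyl)-6-methylphenyl](dimethylamino)methoxide | COC(OC)c1ccc(C)c(C(O[Mg]Cl)N(C)C)c1Br | intermediate
7 | 2-bromo-3-(dimethoxymethyl)-6-methylbenzaldehyde | COC(OC)c1ccc(C)c(C=O)c1Br | intermediate
8 | guaiazulene (7-isopropyl-1,4-dimethylazulene) | CC(C)c1ccc(C)c2ccc(C)c2c1 | starting material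
9 | 3-iodoguaiazulene | Ic1cc(C)c2cc(C(C)C)ccc(C)c1-2 | intermediate
10 | propyne | CC#C | starting material
11 | 3-(prop-1-yn-1-yl)guaiazulene | CC#Cc1cc(C)c2cc(C(C)C)ccc(C)c1-2 | intermediate
12 | 4-(dimethoxymethyl)-2-(guaiazulen-3-yl)-3,7-dimethyl-1H-inden-1-one | COC(OC)c1ccc(C)c2c1C(C)=C(c1cc(C)c3cc(C(C)C)ccc(C)c1-3)C2=O | intermediate
13 | 2-(guaiazulen-3-yl)-3,7-dimethyl-1-oxo-1H-indene-4-carbaldehyde | CC1=C(c2cc(C)c3cc(C(C)C)ccc(C)c2-3)C(=O)c2c(C)ccc(C=O)c21 | target

**Step count**
Total steps: 7. Longest linear sequence: 5 steps (steps 1, 2, 3, 6, 7); the azulene branch (steps 4, 5) joins at step 6.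

**Steps most likely to fail**

Step 2. Deprotonation between iodine and the acetal carbon may be incomplete, or iodine may migrate between aryllithium species or be lost as LiI through an aryne before bromine transfer. The fallback moves the metalation to a more acidic substrate and to magnesium. It sets out from 1: I2 and aqueous NH3 in THF should convert the aldehyde into 3-iodo-4-methylbenzonitrile F1. TMPMgCl·LiCl in THF at 0 °C should magnesiate between nitrile and iodine to give (2-cyano-6-iodo-5-methylphenyl)magnesium chloride F2, which is not prone to aryne formation or halogen migration. BrCCl2CCl2Br then gives 2-bromo-3-iodo-4-methylbenzonitrile F3. i-Bu2AlH in toluene at −78 °C with acidic work-up gives 2-bromo-3-iodo-4-methylbenzaldehyde F4, and acetalisation under the conditions of step 1 comes back to the route at 4.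

Step 6. Oxidative addition into the C–Br bond flanked by the formyl and acetal carbons may be slow, leaving time for alkyne oligomerisation, breakdown of the azulene at 100 °C and erosion of insertion regiochemistry. The fallback keeps the same two bonds but moves the difficult oxidative addition to a step without azulene and starts the annulation by transmetalation. It sets out from 7: Miyaura borylation (B2pin2, PdCl2(dppf), KOAc, dioxane, 90 °C) should give 3-(dimethoxymethyl)-6-methyl-2-(4,4,5,5-tetramethyl-1,3,2-dioxaborolan-2-yl)benzaldehyde F5. [Rh(OH)(cod)]2-catalysed arylative cyclisation with 11 in dioxane/water at 60–90 °C should give racemic 4-(dimethoxymethyl)-2-(guaiazulen-3-yl)-3,7-dimethyl-1H-inden-1-ol F6. MnO2 in CH2Cl2 oxidises this allylic, benzylic alcohol and comes back to the route at 12.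

Step 4. The iodoazulene may dimerise oxidatively and decompose during handling and in the coupling of step 5. The fallback avoids any haloazulene and sets out from 8: Vilsmeier–Haack formylation (POCl3, DMF) should give guaiazulene-3-carbaldehyde F7. Corey–Fuchs olefination (CBr4, PPh3, CH2Cl2, 0 °C) gives 3-(2,2-dibromovinyl)guaiazulene F8. n-BuLi (2 equiv) in THF at −78 °C gives lithium (guaiazulen-3-yl)acetylide F9, which is methylated in the same flask with MeI and comes back to the route at 11.

**Further compounds**
F1 | step 2 | 3-iodo-4-methylbenzonitrile | Cc1ccc(C#N)cc1I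
F2 | step 2 | (2-cyano-6-iodo-5-methylphenyl)magnesium chloride | Cc1ccc(C#N)c([Mg]Cl)c1I
F3 | step 2 | 2-bromo-3-iodo-4-methylbenzonitrile | Cc1ccc(C#N)c(Br)c1I
F4 | step 2 | 2-bromo-3-iodo-4-methylbenzaldehyde | Cc1ccc(C=O)c(Br)c1I
F5 | step 6 | 3-(dimethoxymethyl)-6-methyl-2-(4,4,5,5-tetramethyl-1,3,2-dioxaborolan-2-yl)benzaldehyde | COC(OC)c1ccc(C)c(C=O)c1B1OC(C)(C)C(C)(C)O1
F6 | step 6 | racemic 4-(dimethoxymethyl)-2-(guaiazulen-3-yl)-3,7-dimethyl-1H-inden-1-ol | COC(OC)c1ccc(C)c2c1C(C)=C(c1cc(C)c3cc(C(C)C)ccc(C)c1-3)C2O
F7 | step 4 | guaiazulene-3-carbaldehyde | O=Cc1cc(C)c2cc(C(C)C)ccc(C)c1-2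
F8 | step 4 | 3-(2,2-dibromovinyl)guaiazulene | BrC(Br)=Cc1cc(C)c2cc(C(C)C)ccc(C)c1-2
F9 | step 4 | lithium (guaiazulen-3-yl)acetylide | [Li]C#Cc1cc(C)c2cc(C(C)C)ccc(C)c1-2
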